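The runs come from a simulation for substances that don't exist; the scatter is artificial.

Hold one balance fixed: first product can gain no more than the substrate still has to give.

| setting | teal | grey | flask |
|---|---|---|---|
| substrate | 20 mM (fed, over 30 h) | 10 mM (fed, over 30 h) | 20 mM (fed, over 30 h) |
| gas | 3.3 mM (held) | 3.3 mM (held) | 3.3 mM (held) |
| remark | the very flask that is asked about, followed so far | run made earlier |  |
| time |  |  | 15 d |

- teal (time / d: first product / %, substrate / %): 1.04: 11.8, 52.6; 1.25: 15.7, 61.2; 1.67: 21.3, 45.9; 2.50: 30.6, 23.2; 3.00: 33.6, 13.5; 5.00: 34.3, 0.6
- grey (time / d: first product / %, substrate / %): 1.04: 15.0, 43.8; 1.67: 25.7, 29.6; 2.08: 30.1, 16.7; 3.00: 31.4, 4.1; 4.00: 27.1, 1.2; 6.00: 14.2, 0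

(scatter of a reading: 0.3 percentage points)

- at the start none of the gas is in solution
- a reading or a percentage of first product counts all its forms, free or not
- percentages count the whole charge, also what has not yet gone in

1. time up to 15 d at which first product stands highest
2. the amount of first product, in percent of the substrate charged, at that time
3. the first time at which first product reaches 11%, in the same percent

Turn the question round: what would put the highest first product of the teal flask at 15 d, not early? At 5.00 d the teal run reads 0.6% of its substrate left, so the loss of first product in the teal flask would have to stay below this, my own limit: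

limit = 0.6% × 20 mM / (15 d − 5.00 d) = 0.0120 mM d⁻¹

Read the loss from the grey run, where substrate falls away. Call D the drain, the average amount of first product the grey run loses per day once substrate is nearly used, an apparent zero-order loss:

D = (31.4% − 14.2%) × 10 mM / (6.00 d − 3.00 d) = 0.573 mM d⁻¹

Carry D to the teal flask as the same amount per day, a guess from one run. It stands 47.8 times above the limit, so expect an early peak in the teal flask.

The forecast says 3.8 d, 35.6% and 1 d, taking about 0.6 mM/d where I take D, and of the grey run once substrate has gone it says “the loss is nearly zero-order”.

The flask gives 4.05 d, 35.7% and 0.966 d.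

    substrate + reagent → first product (k = 14.0 L mol⁻¹ h⁻¹)
    substrate + reagent → other mono adduct (k = 19.0 L mol⁻¹ h⁻¹)
    reagent + first product → double product (k = 5.80 L mol⁻¹ h⁻¹)
    reagent + other mono adduct → double product (k = 14.0 L mol⁻¹ h⁻¹)
    crystals ⇌ first product, rate k5*(cs5 - [first product]) while solid is left; crystals form when [first product] > cs5 (solubility = 1.60 mM, k = 0.660 h⁻¹)
    gas ⇌ reagent, rate k6*(csat - [reagent]) (kL = 0.150 h⁻¹)

Take the teal flask at 4.05 d and charge its first product D from there. At D its 35.7% of 20 mM needs 12.5 d to clear, but 10.9 d remain, so reckon 4.33% left; the flask holds 3.59% at 15.0 d. Now cut the charge to 8.0 mM, all else held. The highest first product of that flask, 30.1%, is 2.41 mM, which at D needs 4.20 d to clear, less time than the teal flask needs. At 15.0 d that flask holds 0.158%.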